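(The runs stem from a simulated flask with made-up constants, noise included.)

What will stand in the flask at 4.0 min, when you take it over?

1. amount of left-handed product in the flask at 4.0 min, in percent of the left-handed substrate and right-handed substrate together charged
2. amount of left-handed substrate in the flask at 4.0 min, in percent of the left-handed substrate and right-handed substrate together charged
3. amount of right-handed substrate in the flask at 4.0 min, in percent of the left-handed substrate and right-handed substrate together charged
4. amount of right-handed product in the flask at 4.0 min, in percent of the left-handed substrate and right-handed substrate together charged

It holds the racemate, held gas and single-handed catalyst at 0.2 mol%. The eta and beta runs differ from it in loading and end earlier.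

common to all: left-handed substrate 0.10 M; right-handed substrate 0.10 M; gas 4.9 mM (held)

|  | catalyst | remark | time |
|---|---|---|---|
| eta | 0.13 mol% | run made earlier |  |
| beta | 0.3 mol% | run made earlier |  |
| flask | 0.2 mol% |  | 4.0 min |

| run | time / min | left-handed product / % | left-handed substrate / % |
|---|---|---|---|
| eta | 0.250 | 1.1 | 48.6 |
| eta | 0.667 | 4.1 | 45.1 |
| eta | 1.33 | 9.1 | 40.6 |
| eta | 3.00 | 19.3 | 29.9 |
| beta | 0.417 | 3.0 | 46.5 |
| beta | 1.00 | 9.8 | 40.6 |
| beta | 2.00 | 19.6 | 31.9 |
| beta | 3.00 | 26.6 | 24.0 |

(each reading ± 0.5 percentage points)

- catalyst is single-handed; left-handed substrate and right-handed substrate are mirror images of each other, charged as a racemate, each of them at the stated concentration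
- at the start none of the gas is in solution

Work in powers of ten. Let f be the left-handed substrate as a fraction of its own charge, and read how many powers of ten of f go per minute, a slope treated as pseudo-first-order on a base-ten scale. The late readings give 0.0796 min⁻¹ in eta and 0.114 min⁻¹ in beta. The logarithm of their ratio over that of the loadings gives an apparent order in catalyst of 0.432, so I reckon your flask at 0.0958 min⁻¹, its decade rate.

The eta line, run back to the charge, starts late by 0.193 min, and no gas is in solution at the start. Taking the same delay for your flask, I reckon that by 4.0 min it will have lost 0.365 decades, which puts 21.6% of the two substrates charged together at left-handed substrate and 28.4% at left-handed product. Neither run read the right-handed side, so I commit to no figure there. Leave the gas alone: the slopes were read at this same saturation.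

The forecast gave left-handed product 28.2%, left-handed substrate 21.8%, right-handed substrate 44% and right-handed product 6%, saying of that side “I guess modest conversion”.

The flask gives left-handed product 29.0%, left-handed substrate 21.0%, right-handed substrate 36.4% and right-handed product 13.6%.

    reagent + catalyst + left-handed substrate → catalyst + left-handed product (k = 7900 M⁻² s⁻¹)
    reagent + catalyst + right-handed substrate → catalyst + right-handed product (k = 2900 M⁻² s⁻¹)
    gas ⇌ reagent, rate k3*(csat - [reagent]) (kL = 0.140 s⁻¹)

The flask keeps 42% of its left-handed charge, less than the 73% of its right-handed charge. For a neighbour flask with 0.5 mol% of catalyst the decade rate reckons to 0.142 min⁻¹, which gives 14.4% as left-handed substrate, and that neighbour flask holds 12.7%.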